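**Compound numbers used throughout:** 1 dianhydride, 2 half-ester, 3 diol diester (not isolated), 4 bis-lactone, 5 bis-lactol, 6 Ohira–Bestmann reagent, 7 diyne diol, 8 diyne diacid, 9 (R)-danshensu, 10 tribenzyl danshensu, 11 diyne with both arms, 12 butane-2,3-dione, 13 bis(silyloxy)diene, 14 bis(cyclohexadienyl) compound, 15 silylated arene, 16 tetraphenol, 17 target.

## The problem

The target 17 is a twofold-symmetric cyclobutane whose four contiguous ring stereocentres are all R: C1 and C2 carry the (R)-danshensu ester arms trans to each other, C3 and C4 carry 3,4-dihydroxyphenyl rings trans to each other, and each ester is cis to the aryl group on its neighbour (C1/C4 and C2/C3). This is the pattern of a head-to-head dimer of Z-configured caffeate halves, so photodimerisation of the natural E-esters, which gives trans aryl/ester pairs, cannot assemble the ring. The two cis aryl/ester pairs are contra-thermodynamic, and every ring carbon α to a carbonyl can epimerise under base toward the all-trans isomer. The arm stereocentres are too remote to control the ring, so the ring needs its own source of absolute configuration. The arms are held by secondary α-acyloxy ester links that are prone to hydrolysis, transesterification and racemisation under base, and the four oxidation-prone catechols and the two acids must be unveiled under neutral conditions at the end. The enabling feature is that the ipso carbons of the catechol rings on C3 and C4, together with the carbonyl carbons on C1 and C2, are four exocyclic carbons on a cis,trans,cis cyclobutane, which is exactly the arrangement in the meso dianhydride 1. If the two ipso carbons are carried as ethynyl carbons, each catechol ring can be grown on an alkyne from a four-carbon dioxygenated diene, so the C3–aryl and C4–aryl bonds never have to be formed at a stereocentre.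

## Retrosynthesis

**17 back to 15.** The six O–benzyl bonds of the arms and the four O–Si bonds of the ring catechols are cut. Two kinds of protection are accepted because the ring oxygens arrive from the diene as silyl enol ethers. The arms need groups that survive carbodiimide coupling, the cobalt/zinc medium and a quinone oxidant, and that leave without acid or base. The forward steps must let fluoride spare four esters (15 to 16) and let hydrogenolysis spare the cyclobutane and the homobenzylic ester C–O bonds (16 to 17).

**15 back to 14.** Two hydrogens are added back to each new arene, giving two 4,5-bis(silyloxy)cyclohexa-1,4-diene rings. This exposes a [4+2] retron with both oxygens already on the right carbons. The forward dehydrogenation must be faster than oxidation of the electron-rich benzylic positions of the arms.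

**14 back to 11 and 13 (key disconnection).** In each cyclohexadiene the two bonds between the former alkyne carbons and the diene termini are cut, four C–C bonds in all, so one molecule of 11 is matched with two molecules of 13. The neighbouring cuts are the C3–aryl and C4–aryl bonds themselves, by cross-coupling or C–H arylation, or the cyclobutane bonds by [2+2]. The first kind makes bonds at stereocentres next to epimerisable carbons, and the second gives the wrong relative configuration. Here the precursor 11 is two rings and four oxygen functions poorer, and its stereocentres are untouched. The forward reaction must be neutral, twofold, and selective for cross-cycloaddition over alkyne oligomerisation.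

**13 back to 12.** Two O–Si bonds are cut. The symmetrical diene comes in one step from the diketone 12, and its symmetry removes any regiochemical question from the key step.

**11 back to 8 and 10, and 10 back to 9.** The two ester C–O bonds between the ring carboxyls and the arms are cut, which releases the diacid 8 and two molecules of the alcohol 10. Attaching the arms at the dianhydride stage would be shorter, but every later step on the way to the alkynes would then run next to the arm esters. A hydroxymethyl group cis to an arm ester lactonises and expels the arm, and basic alkyne-forming conditions transesterify and racemise it. Joining the arms to the diyne diacid 8 avoids this and acylates while the ring neighbours are slim ethynyl groups. The alcohol 10 is one step from natural 9. The forward step must be a twofold acylation of a secondary α-hydroxy ester without epimerisation of the activated acid.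

**8 back to 7, 5 (with 6) and 4.** The carboxyls are taken back to hydroxymethyl groups (7). Each C≡C bond is cut to a lactol carbon, with the terminal alkyne carbon supplied by 6. The lactols 5 come from the bis-lactone 4. The lactone differentiates the two kinds of ring substituent: its C=O carbons become alkynes and its CH2O carbons return to carboxyl. The precursor 4 is a rigid, twofold-symmetric tricycle in which no free aldehyde or acid sits next to a leaving group. The forward steps must homologate a masked aldehyde without epimerising its α-carbon.

**4 back to 2 (through 3) and 1.** The two lactone C–O bonds are cut to the half-ester 2, and the two methyl ester bonds to the dianhydride 1. Compound 1 is achiral with four equivalent carbonyls. The two within one anhydride ring are enantiotopic, and those on adjacent carbons of different rings are homotopic. A reagent-controlled choice within each ring therefore picks a homotopic pair and gives the twofold-symmetric 1,2-diacid 3,4-diester 2. A single wrong choice gives a separable centrosymmetric regioisomer, not the enantiomer. This step sets the absolute configuration of the whole ring from a commercial compound that already has the cis,trans,cis array.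

## Roads not taken

Alternative 1: The C3–aryl and C4–aryl bonds are cut.
- Forward step: Pd(OAc)2 with AgOAc would arylate (1R,2R)-N1,N2-di(quinolin-8-yl)cyclobutane-1,2-dicarboxamide A1 twice with 1,2-bis(benzyloxy)-4-iodobenzene A2, giving the diaryl diamide A3.
- Merits: each amide directs divalent palladium to the cis hydrogen of the adjacent methylene, which is the relative configuration the target needs. The absolute configuration comes from an enantiopure trans-diacid. The route is several steps shorter than the chosen one and forms the aryl bonds directly.
- Weak points: the second arylation must take place on the carbon next to the first aryl group. Both aminoquinoline amides must then be cleaved at carbons where the cis aryl/carbonyl relation is contra-thermodynamic, and forcing hydrolysis or N-activation invites epimerisation to the all-trans isomer. The freed acids, now flanked by cis aryl groups, must be esterified with the hindered alcohol 10.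
- Comparison: this road is better in step count and in directness. The chosen plan sets against it that the cis ester/aryl pairs are never exposed to amide cleavage or strong base, and that the arms are attached beside ethynyl groups instead of aryl groups.

Alternative 2: The C1=C2 bond of a cyclobutene is cut by ring contraction.
- Forward step: di-tert-butyl trans-3,4-bis[3,4-bis(benzyloxy)phenyl]thiolane-2,5-dicarboxylate 1,1-dioxide A4 would be α-halogenated with CBr2F2 and KOH on Al2O3, close to the episulfone and lose SO2, giving the cyclobutene diester A5.
- Merits: the trans-diaryl relation can be set early in a five-membered ring, and SO2 extrusion is a dependable way to a strained ring.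
- Weak points: A5 has lost the stereocentres at C1 and C2. Hydrogenation adds both hydrogens to one face and gives cis esters. Equilibration gives the all-trans isomer. The target needs trans esters that are each cis to an aryl group, which neither kinetic nor thermodynamic control provides. A trans-3,4-diarylcyclobutene is also prone to conrotatory ring opening to a diene, and the tert-butyl esters still have to be exchanged for the arms.
- Comparison: in early, robust aryl installation this road is as good as the chosen plan. The chosen plan sets against it that all four ring stereocentres are present from the first step and are only preserved afterwards.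

Alternative 3: The two ester C–O bonds between ring and arms are cut at the dianhydride stage.
- Forward step: the lithium alkoxide of 10, paired with a matched cinchona alkaloid, would open both rings of 1 at a homotopic carbonyl pair and give the diester diacid A6.
- Merits: this is the most convergent way to the ester bonds. One step sets regiochemistry, ring configuration and both arms. Its symmetry argument is the same as in step 1 of the chosen route.
- Weak points: a bulky chiral secondary alkoxide opens anhydrides in an uncatalysed background reaction that bypasses the alkaloid. Matched and mismatched pairing must also be sorted out. A6 then carries two free acids cis to base-labile arm esters. Reducing the acids gives hydroxymethyl groups that lactonise onto the arms and expel them. Decarboxylative arylation would pass through ring radicals that erase the cis relation.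
- Comparison: in reaching the ester bonds this road is shorter. The chosen plan gives that up by using methanol as the nucleophile and adding the arms five steps later. In exchange it turns the lactonisation into the device that tells alkyne carbons from carboxyl carbons.

Key step: step 9

Assumption: quinine is taken to show on 1 the sense it shows on simple bicyclic cis-anhydrides (ester at the ring carbon drawn as ester-bearing in 2); quinidine, its pseudo-enantiomer, would be used if the sense proved opposite.

In the names below, "arm" means the (2R)-1-(benzyloxy)-3-[3,4-bis(benzyloxy)phenyl]-1-oxopropan-2-yl group, the O-bound residue of alcohol 10.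

**Step 1**
Reactants: 1 cyclobutane-1,2,3,4-tetracarboxylic dianhydride (cis,trans,cis; meso)
Product: 2 (1S,2S,3S,4S)-3,4-bis(methoxycarbonyl)cyclobutane-1,2-dicarboxylic acid
Conditions: quinine (2.2 equiv), MeOH (6 equiv), toluene/CCl4 1:1, −55 °C; aq. HCl work-up, quinine recovered
Reagents that add atoms: methanol, CO
Why: Alkaloid-mediated desymmetrising methanolysis of meso cyclic anhydrides, a reaction type known for cyclobutane-fused anhydrides, in which one molecule of methanol opens each anhydride ring; the two carbonyls that become esters are homotopic, so the same preference of the quinine–methanol pair in both rings gives the twofold-symmetric half-ester and sets all four ring centres, while one wrong opening gives a separable centrosymmetric regioisomer, so the enantiomeric purity of 2 should be statistically amplified.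

**Step 2**
Reactants: 2 (1S,2S,3S,4S)-3,4-bis(methoxycarbonyl)cyclobutane-1,2-dicarboxylic acid
Product: 4 (1S,2S,6S,7S)-4,9-dioxatricyclo[5.3.0.0^2,6]decane-3,10-dione (twofold-symmetric bis-γ-lactone), via diol diester 3 (not isolated)
Conditions: BH3·SMe2, THF, 0 °C to rt; MeOH quench; then p-TsOH (cat.), toluene, 60 °C
Reagents that add atoms: none
Why: Borane reduces carboxylic acids much faster than methyl esters (chemoselective reduction of half-esters), and each new hydroxymethyl group is cis to a methyl ester, so acid-catalysed lactonisation closes two cis-fused γ-lactones without touching a ring stereocentre; the lactone C=O carbons are now marked for the alkynes and the CH2O carbons for the carboxyls.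

**Step 3**
Reactants: 4 (1S,2S,6S,7S)-4,9-dioxatricyclo[5.3.0.0^2,6]decane-3,10-dione
Product: 5 (1S,2S,6S,7S)-4,9-dioxatricyclo[5.3.0.0^2,6]decane-3,10-diol (bis-lactol, mixture of anomers)
Conditions: i-Bu2AlH (2.2 equiv), CH2Cl2, −78 °C; aq. KNaC4H4O6 work-up
Reagents that add atoms: none
Why: Partial reduction of γ-lactones to lactols with i-Bu2AlH at low temperature is standard; the aluminium hemiacetal persists at −78 °C and collapses only on work-up, which holds back over-reduction, and the lactol keeps the aldehyde masked beside its cis hydroxymethyl neighbour.

**Step 4**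
Reactants: 5 (1S,2S,6S,7S)-4,9-dioxatricyclo[5.3.0.0^2,6]decane-3,10-diol; 6 dimethyl (1-diazo-2-oxopropyl)phosphonate (two molecules per molecule of 5, one for each lactol)
Product: 7 [(1R,2R,3R,4R)-3,4-diethynylcyclobutane-1,2-diyl]dimethanol
Conditions: 6 (2.6 equiv), K2CO3 (4 equiv), MeOH, 0 °C to rt
Reagents that add atoms: second molecule of reagent 6, COP(=O)(OC)C(=[N+]=[N-])C(C)=O
Why: Twofold Seyferth–Gilbert homologation in the Ohira–Bestmann version, known for lactols: methanolysis of 6 gives the dimethyl (diazomethyl)phosphonate anion, which adds to the small equilibrium share of hydroxy aldehyde, and loss of dimethyl phosphate and N2 with a 1,2-hydrogen shift gives each terminal alkyne, each molecule of 6 supplying one alkyne carbon; since the aldehyde rests as the lactol, its α-carbon is little exposed to base and the cis relation to the hydroxymethyl group should be kept.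

**Step 5**
Reactants: 7 [(1R,2R,3R,4R)-3,4-diethynylcyclobutane-1,2-diyl]dimethanol
Product: 8 (1R,2R,3R,4R)-3,4-diethynylcyclobutane-1,2-dicarboxylic acid
Conditions: TEMPO (cat.), PhI(OAc)2 (4.4 equiv), MeCN/H2O 1:1, rt
Reagents that add atoms: water, O
Why: Oxoammonium-mediated oxidation of primary alcohols through the aldehyde hydrate to carboxylic acids, a mild and slightly acidic method that tolerates terminal alkynes and should not epimerise the ring; a lactone between the two trans hydroxymethyl groups would be trans-fused to the four-membered ring and is too strained to compete.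

**Step 6**
Reactants: 9 (R)-danshensu, (2R)-3-(3,4-dihydroxyphenyl)-2-hydroxypropanoic acid
Product: 10 benzyl (2R)-3-[3,4-bis(benzyloxy)phenyl]-2-hydroxypropanoate
Conditions: BnBr (3.3 equiv), K2CO3, DMF, rt
Reagents that add atoms: benzyl bromide, BrCc1ccccc1
Why: Carbonate deprotonates only the carboxylic acid and the two phenols, so Williamson etherification and carboxylate alkylation take up three benzyl groups and leave the secondary alcohol free; the stereocentre takes no part.

**Step 7**
Reactants: 8 (1R,2R,3R,4R)-3,4-diethynylcyclobutane-1,2-dicarboxylic acid; 10 benzyl (2R)-3-[3,4-bis(benzyloxy)phenyl]-2-hydroxypropanoate (two molecules per molecule of 8, one for each carboxyl group)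
Product: 11 bis(arm) (1R,2R,3R,4R)-3,4-diethynylcyclobutane-1,2-dicarboxylate
Conditions: 10 (2.2 equiv), EDC·HCl (2.6 equiv), DMAP (0.2 equiv), CH2Cl2, 0 °C to rt
Reagents that add atoms: second molecule of alcohol 10, O[C@H](Cc1ccc(OCc2ccccc2)c(OCc2ccccc2)c1)C(=O)OCc1ccccc1
Why: Twofold Steglich esterification in which each carboxyl group of 8 is activated by the carbodiimide and acylates one molecule of 10, so the diester carries two arms and the water of both condensations ends up in the urea; the α-hydroxy ester reacts at oxygen with retention at its stereocentre, the trans diacid cannot close to a cyclic anhydride, and the slim ethynyl neighbours leave both carboxyls open. DMAP is kept catalytic and the temperature low so that the activated acyl groups do not epimerise by way of a ketene.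

**Step 8**
Reactants: 12 butane-2,3-dione
Product: 13 2,3-bis(tert-butyldimethylsilyloxy)buta-1,3-diene
Conditions: TBSOTf (2.2 equiv), Et3N, CH2Cl2, 0 °C to rt
Reagents that add atoms: tert-butyldimethylsilyl trifluoromethanesulfonate, CC(C)(C)[Si](C)(C)OS(=O)(=O)C(F)(F)F
Why: Twofold soft enolisation and O-silylation of a 1,2-diketone (silyl enol ether formation); both enolisations can only go toward the methyl groups, which gives the symmetrical 2,3-dioxygenated diene.

**Step 9**
Reactants: 11 bis(arm) (1R,2R,3R,4R)-3,4-diethynylcyclobutane-1,2-dicarboxylate; 13 2,3-bis(tert-butyldimethylsilyloxy)buta-1,3-diene (two molecules per molecule of 11, one for each ethynyl group)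
Product: 14 bis(arm) (1R,2R,3R,4R)-3,4-bis[4,5-bis(tert-butyldimethylsilyloxy)cyclohexa-1,4-dien-1-yl]cyclobutane-1,2-dicarboxylate
Conditions: CoBr2(Ph2PCH2CH2PPh2) (cat.), Zn, ZnI2, 13 (4 equiv), CH2Cl2, rt
Reagents that add atoms: second molecule of diene 13, C=C(O[Si](C)(C)C(C)(C)C)C(=C)O[Si](C)(C)C(C)(C)C
Why: Zn reduces the CoBr2 complex to a monovalent cobalt species and ZnI2 takes up halide to free coordination sites; the diene binds s-cis and the alkyne side-on, oxidative cyclisation gives a trivalent cobalt allyl–vinyl metallacycle, and reductive elimination releases the cyclohexa-1,4-diene and returns monovalent cobalt. The closest known reaction type is the cobalt-catalysed neutral [4+2] cycloaddition of non-activated terminal alkynes with 2-substituted and 2,3-disubstituted buta-1,3-dienes, silyloxy dienes included. Each of the two six-membered rings closes by an intermolecular metal-mediated [4+2] annulation in which the two alkyne carbons join C1 and C4 of one molecule of 13, so four C–C bonds form in all and two molecules of 13 are incorporated. No stereocentre is created. The selectivity needed is cross-cycloaddition over alkyne cyclotrimerisation, which the chelating diphosphine and the excess of diene favour, and the trans placing of the two ethynyl groups keeps them from coupling with each other at one metal; regiochemistry does not arise because 13 is symmetrical. The four ring stereocentres and the two arm stereocentres should survive because the medium is neutral and non-nucleophilic and no radical or carbanion is formed at a ring carbon.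

**Step 10**
Reactants: 14 bis(arm) (1R,2R,3R,4R)-3,4-bis[4,5-bis(tert-butyldimethylsilyloxy)cyclohexa-1,4-dien-1-yl]cyclobutane-1,2-dicarboxylate
Product: 15 bis(arm) (1R,2R,3R,4R)-3,4-bis[3,4-bis(tert-butyldimethylsilyloxy)phenyl]cyclobutane-1,2-dicarboxylate
Conditions: DDQ (2.2 equiv), toluene, 0 °C to rt
Reagents that add atoms: none
Why: Dehydrogenation of 1,4-cyclohexadienes by a high-potential quinone: hydride abstraction from a doubly allylic CH2 gives a silyloxy-stabilised cyclohexadienyl cation that loses a proton to the arene; this is much faster than attack on benzyl ethers or benzylic C–H bonds, so a near-stoichiometric amount at low temperature should leave the arms alone.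

**Step 11**
Reactants: 15 bis(arm) (1R,2R,3R,4R)-3,4-bis[3,4-bis(tert-butyldimethylsilyloxy)phenyl]cyclobutane-1,2-dicarboxylate
Product: 16 bis(arm) (1R,2R,3R,4R)-3,4-bis(3,4-dihydroxyphenyl)cyclobutane-1,2-dicarboxylate
Conditions: HF·pyridine, THF/pyridine, 0 °C to rt
Reagents that add atoms: none
Why: Fluoride-driven cleavage of aryl silyl ethers under buffered acidic conditions; benzyl ethers, benzyl esters and the α-acyloxy ester links are inert to it, and no base is present that could epimerise the ring or oxidise the freed catechols.

**Step 12**
Reactants: 16 bis(arm) (1R,2R,3R,4R)-3,4-bis(3,4-dihydroxyphenyl)cyclobutane-1,2-dicarboxylate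
Product: 17 (2R,2'R)-2,2'-{[(1R,2R,3R,4R)-3,4-bis(3,4-dihydroxyphenyl)cyclobutane-1,2-dicarbonyl]bis(oxy)}bis[3-(3,4-dihydroxyphenyl)propanoic acid]
Conditions: H2 (1 atm), Pd/C, THF/MeOH, rt
Reagents that add atoms: none
Why: Catalytic hydrogenolysis of four benzyl ethers and two benzyl esters under neutral conditions; the arm ester C–O bonds are homobenzylic and the aryl-substituted cyclobutane is not cleaved under these mild conditions, so the free acid should be obtained by filtration and evaporation.

## Compound list

1 | cyclobutane-1,2,3,4-tetracarboxylic dianhydride (cis,trans,cis; meso) | O=C2OC(=O)[C@H]1[C@H](C(=O)OC3=O)[C@H]3[C@H]12 | starting material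
2 | (1S,2S,3S,4S)-3,4-bis(methoxycarbonyl)cyclobutane-1,2-dicarboxylic acid | OC(=O)[C@H]1[C@H](C(=O)O)[C@H](C(=O)OC)[C@H]1C(=O)OC | intermediate
3 | dimethyl (1S,2S,3S,4S)-3,4-bis(hydroxymethyl)cyclobutane-1,2-dicarboxylate (diol diester) | OC[C@H]1[C@H](CO)[C@H](C(=O)OC)[C@H]1C(=O)OC | intermediate (not isolated)
4 | (1S,2S,6S,7S)-4,9-dioxatricyclo[5.3.0.0^2,6]decane-3,10-dione | O=C2OC[C@H]1[C@H](COC3=O)[C@H]3[C@H]12 | intermediate
5 | (1S,2S,6S,7S)-4,9-dioxatricyclo[5.3.0.0^2,6]decane-3,10-diol (mixture of anomers at C3 and C10) | OC2OC[C@H]1[C@H](COC3O)[C@H]3[C@H]12 | intermediate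
6 | dimethyl (1-diazo-2-oxopropyl)phosphonate | COP(=O)(OC)C(=[N+]=[N-])C(C)=O | starting material
7 | [(1R,2R,3R,4R)-3,4-diethynylcyclobutane-1,2-diyl]dimethanol | OC[C@H]1[C@H](CO)[C@H](C#C)[C@H]1C#C | intermediate
8 | (1R,2R,3R,4R)-3,4-diethynylcyclobutane-1,2-dicarboxylic acid | OC(=O)[C@H]1[C@H](C(=O)O)[C@H](C#C)[C@H]1C#C | intermediate
9 | (R)-danshensu, (2R)-3-(3,4-dihydroxyphenyl)-2-hydroxypropanoic acid | O[C@H](Cc1ccc(O)c(O)c1)C(=O)O | starting material
10 | benzyl (2R)-3-[3,4-bis(benzyloxy)phenyl]-2-hydroxypropanoate | O[C@H](Cc1ccc(OCc2ccccc2)c(OCc2ccccc2)c1)C(=O)OCc1ccccc1 | intermediate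
11 | bis{(2R)-1-(benzyloxy)-3-[3,4-bis(benzyloxy)phenyl]-1-oxopropan-2-yl} (1R,2R,3R,4R)-3,4-diethynylcyclobutane-1,2-dicarboxylate | O=C(O[C@H](Cc1ccc(OCc2ccccc2)c(OCc2ccccc2)c1)C(=O)OCc1ccccc1)[C@H]1[C@H](C(=O)O[C@H](Cc2ccc(OCc3ccccc3)c(OCc3ccccc3)c2)C(=O)OCc2ccccc2)[C@H](C#C)[C@H]1C#C | intermediate
12 | butane-2,3-dione | CC(=O)C(C)=O | starting material
13 | 2,3-bis(tert-butyldimethylsilyloxy)buta-1,3-diene | C=C(O[Si](C)(C)C(C)(C)C)C(=C)O[Si](C)(C)C(C)(C)C | intermediate
14 | bis{(2R)-1-(benzyloxy)-3-[3,4-bis(benzyloxy)phenyl]-1-oxopropan-2-yl} (1R,2R,3R,4R)-3,4-bis[4,5-bis(tert-butyldimethylsilyloxy)cyclohexa-1,4-dien-1-yl]cyclobutane-1,2-dicarboxylate | O=C(O[C@H](Cc1ccc(OCc2ccccc2)c(OCc2ccccc2)c1)C(=O)OCc1ccccc1)[C@H]1[C@H](C(=O)O[C@H](Cc2ccc(OCc3ccccc3)c(OCc3ccccc3)c2)C(=O)OCc2ccccc2)[C@H](C2=CCC(O[Si](C)(C)C(C)(C)C)=C(O[Si](C)(C)C(C)(C)C)C2)[C@H]1C1=CCC(O[Si](C)(C)C(C)(C)C)=C(O[Si](C)(C)C(C)(C)C)C1 | intermediate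
15 | bis{(2R)-1-(benzyloxy)-3-[3,4-bis(benzyloxy)phenyl]-1-oxopropan-2-yl} (1R,2R,3R,4R)-3,4-bis[3,4-bis(tert-butyldimethylsilyloxy)phenyl]cyclobutane-1,2-dicarboxylate | O=C(O[C@H](Cc1ccc(OCc2ccccc2)c(OCc2ccccc2)c1)C(=O)OCc1ccccc1)[C@H]1[C@H](C(=O)O[C@H](Cc2ccc(OCc3ccccc3)c(OCc3ccccc3)c2)C(=O)OCc2ccccc2)[C@H](c2ccc(O[Si](C)(C)C(C)(C)C)c(O[Si](C)(C)C(C)(C)C)c2)[C@H]1c1ccc(O[Si](C)(C)C(C)(C)C)c(O[Si](C)(C)C(C)(C)C)c1 | intermediate
16 | bis{(2R)-1-(benzyloxy)-3-[3,4-bis(benzyloxy)phenyl]-1-oxopropan-2-yl} (1R,2R,3R,4R)-3,4-bis(3,4-dihydroxyphenyl)cyclobutane-1,2-dicarboxylate | O=C(O[C@H](Cc1ccc(OCc2ccccc2)c(OCc2ccccc2)c1)C(=O)OCc1ccccc1)[C@H]1[C@H](C(=O)O[C@H](Cc2ccc(OCc3ccccc3)c(OCc3ccccc3)c2)C(=O)OCc2ccccc2)[C@H](c2ccc(O)c(O)c2)[C@H]1c1ccc(O)c(O)c1 | intermediate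
17 | (2R,2'R)-2,2'-{[(1R,2R,3R,4R)-3,4-bis(3,4-dihydroxyphenyl)cyclobutane-1,2-dicarbonyl]bis(oxy)}bis[3-(3,4-dihydroxyphenyl)propanoic acid] | O=C(O[C@H](Cc1ccc(O)c(O)c1)C(=O)O)[C@H]1[C@H](C(=O)O[C@H](Cc2ccc(O)c(O)c2)C(=O)O)[C@H](c2ccc(O)c(O)c2)[C@H]1c1ccc(O)c(O)c1 | target

## Step count and risks

Total step count: 12. Longest linear sequence: 10 steps (steps 1, 2, 3, 4, 5, 7, 9, 10, 11, 12); steps 6 and 8 are side branches.

**Step 9 (key step).** The most likely failure is slow engagement of the hindered, Lewis-acid-sensitive diene 13. Cyclotrimerisation of the terminal alkynes and ZnI2-induced desilylation would then outrun the second cycloaddition, and the reaction would stall at the mono-adduct. The fallback changes the diene class and brings in the second oxygen of each ring later. It sets out from 11. The same cobalt catalysis is run with commercially available 2-(trimethylsilyloxy)buta-1,3-diene, a diene class established in this cycloaddition. It gives bis(arm) (1R,2R,3R,4R)-3,4-bis[4-(trimethylsilyloxy)cyclohexa-1,4-dien-1-yl]cyclobutane-1,2-dicarboxylate F1, the 1,4-relation of ring substituent and silyloxy group being the regiochemistry this catalyst system gives with terminal alkynes. DDQ dehydrogenation with a mildly acidic work-up hydrolyses the aryl trimethylsilyl ethers and gives bis(arm) (1R,2R,3R,4R)-3,4-bis(4-hydroxyphenyl)cyclobutane-1,2-dicarboxylate F2. Ortho-oxygenation of each phenol with IBX in DMF, followed at once by Na2S2O4 reduction of the ortho-quinones, gives the two catechols. The route is rejoined at 16.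

**Step 1.** The most likely failure is slow, heterogeneous reaction of the sparingly soluble dianhydride at −55 °C. An unselective background methanolysis, or a mismatched second opening, would then erode regio- and enantiocontrol. The fallback replaces catalyst control by resolution. It sets out from 1. Uncatalysed methanolysis in refluxing MeOH gives racemic 2 together with 2,4-bis(methoxycarbonyl)cyclobutane-1,3-dicarboxylic acid F3 (centrosymmetric), which is removed by crystallisation. The racemate is resolved by fractional crystallisation of its salt with an enantiopure amine such as 1-phenylethylamine, which returns the route to 2. The mirror-image half-ester (1R,2R,3R,4R)-3,4-bis(methoxycarbonyl)cyclobutane-1,2-dicarboxylic acid F4 is not lost. LiBEt3H reduces its ester groups while the carboxylates are spared, and acid lactonisation then gives the same bis-lactone 4, because exchanging the roles of ester and acid carbons is equivalent to taking the mirror image.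

**Step 4.** The most likely failure is slow opening of the two lactols in carbonate/methanol. The transient α-branched aldehydes could then epimerise toward the trans isomers, which cannot re-close, before they are homologated. The fallback uses olefination and elimination in place of the diazo homologation. It sets out from 5. Wittig reaction with Ph3P=CHCl (from (chloromethyl)triphenylphosphonium chloride and NaN(SiMe3)2, THF, −78 to 0 °C) is a reaction that lactols undergo readily at low temperature. It gives [(1R,2R,3R,4R)-3,4-bis(2-chloroethenyl)cyclobutane-1,2-diyl]dimethanol F5 as an E/Z mixture. Dehydrochlorination with excess LiN(i-Pr)2 (THF, −78 to 0 °C) converts both chloroalkenes into terminal alkynes and rejoins the route at 7.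

**Step 10.** The most likely failure is hydride abstraction by DDQ at the benzylic CH2 groups of the electron-rich arms, or at the cyclobutane C–H bonds once the new rings are aromatic. Silyl loss from the intermediate cation followed by over-oxidation to ortho-quinones is the other risk. The fallback aromatises through the oxygen-bearing carbons instead of by hydride abstraction. It sets out from 14. HF·pyridine cleaves the four silyl enol ethers to bis(arm) (1R,2R,3R,4R)-3,4-bis(5-hydroxy-4-oxocyclohex-1-en-1-yl)cyclobutane-1,2-dicarboxylate F6, a mixture of ketol regioisomers and carbinol epimers. Dess–Martin periodinane oxidises each ketol to the cyclohex-4-ene-1,2-dione, which is the keto tautomer of a catechol and enolises to the arene. A Na2S2O4 work-up returns any ortho-quinone to the catechol. The route is rejoined at 16, bypassing 15.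

## Further compounds

F1 | step 9 | bis{(2R)-1-(benzyloxy)-3-[3,4-bis(benzyloxy)phenyl]-1-oxopropan-2-yl} (1R,2R,3R,4R)-3,4-bis[4-(trimethylsilyloxy)cyclohexa-1,4-dien-1-yl]cyclobutane-1,2-dicarboxylate | O=C(O[C@H](Cc1ccc(OCc2ccccc2)c(OCc2ccccc2)c1)C(=O)OCc1ccccc1)[C@H]1[C@H](C(=O)O[C@H](Cc2ccc(OCc3ccccc3)c(OCc3ccccc3)c2)C(=O)OCc2ccccc2)[C@H](C2=CCC(O[Si](C)(C)C)=CC2)[C@H]1C1=CCC(O[Si](C)(C)C)=CC1
F2 | step 9 | bis{(2R)-1-(benzyloxy)-3-[3,4-bis(benzyloxy)phenyl]-1-oxopropan-2-yl} (1R,2R,3R,4R)-3,4-bis(4-hydroxyphenyl)cyclobutane-1,2-dicarboxylate | O=C(O[C@H](Cc1ccc(OCc2ccccc2)c(OCc2ccccc2)c1)C(=O)OCc1ccccc1)[C@H]1[C@H](C(=O)O[C@H](Cc2ccc(OCc3ccccc3)c(OCc3ccccc3)c2)C(=O)OCc2ccccc2)[C@H](c2ccc(O)cc2)[C@H]1c1ccc(O)cc1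
F3 | step 1 | 2,4-bis(methoxycarbonyl)cyclobutane-1,3-dicarboxylic acid (centrosymmetric meso isomer, each ester cis to one acid) | COC(=O)[C@H]1[C@H](C(=O)O)[C@H](C(=O)OC)[C@H]1C(=O)O
F4 | step 1 | (1R,2R,3R,4R)-3,4-bis(methoxycarbonyl)cyclobutane-1,2-dicarboxylic acid | OC(=O)[C@@H]1[C@@H](C(=O)O)[C@@H](C(=O)OC)[C@@H]1C(=O)OC
F5 | step 4 | [(1R,2R,3R,4R)-3,4-bis(2-chloroethenyl)cyclobutane-1,2-diyl]dimethanol (E/Z mixture) | OC[C@H]1[C@H](CO)[C@H](C=CCl)[C@H]1C=CCl
F6 | step 10 | bis{(2R)-1-(benzyloxy)-3-[3,4-bis(benzyloxy)phenyl]-1-oxopropan-2-yl} (1R,2R,3R,4R)-3,4-bis(5-hydroxy-4-oxocyclohex-1-en-1-yl)cyclobutane-1,2-dicarboxylate (one ketol regioisomer shown, carbinol centres undefined) | O=C(O[C@H](Cc1ccc(OCc2ccccc2)c(OCc2ccccc2)c1)C(=O)OCc1ccccc1)[C@H]1[C@H](C(=O)O[C@H](Cc2ccc(OCc3ccccc3)c(OCc3ccccc3)c2)C(=O)OCc2ccccc2)[C@H](C2=CCC(=O)C(O)C2)[C@H]1C1=CCC(=O)C(O)C1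
A1 | alternative 1 | (1R,2R)-N1,N2-di(quinolin-8-yl)cyclobutane-1,2-dicarboxamide | O=C(Nc1cccc2cccnc12)[C@H]1[C@H](C(=O)Nc2cccc3cccnc23)CC1
A2 | alternative 1 | 1,2-bis(benzyloxy)-4-iodobenzene | Ic1ccc(OCc2ccccc2)c(OCc2ccccc2)c1
A3 | alternative 1 | (1R,2R,3R,4R)-3,4-bis[3,4-bis(benzyloxy)phenyl]-N1,N2-di(quinolin-8-yl)cyclobutane-1,2-dicarboxamide | O=C(Nc1cccc2cccnc12)[C@H]1[C@H](C(=O)Nc2cccc3cccnc23)[C@H](c2ccc(OCc3ccccc3)c(OCc3ccccc3)c2)[C@H]1c1ccc(OCc2ccccc2)c(OCc2ccccc2)c1
A4 | alternative 2 | di-tert-butyl trans-3,4-bis[3,4-bis(benzyloxy)phenyl]thiolane-2,5-dicarboxylate 1,1-dioxide (C2 and C5 undefined) | CC(C)(C)OC(=O)C1S(=O)(=O)C(C(=O)OC(C)(C)C)[C@H](c2ccc(OCc3ccccc3)c(OCc3ccccc3)c2)[C@H]1c1ccc(OCc2ccccc2)c(OCc2ccccc2)c1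
A5 | alternative 2 | di-tert-butyl trans-3,4-bis[3,4-bis(benzyloxy)phenyl]cyclobut-1-ene-1,2-dicarboxylate | CC(C)(C)OC(=O)C1=C(C(=O)OC(C)(C)C)[C@H](c2ccc(OCc3ccccc3)c(OCc3ccccc3)c2)[C@H]1c1ccc(OCc2ccccc2)c(OCc2ccccc2)c1
A6 | alternative 3 | (1R,2R,3R,4R)-3,4-bis({(2R)-1-(benzyloxy)-3-[3,4-bis(benzyloxy)phenyl]-1-oxopropan-2-yl}oxycarbonyl)cyclobutane-1,2-dicarboxylic acid | O=C(O[C@H](Cc1ccc(OCc2ccccc2)c(OCc2ccccc2)c1)C(=O)OCc1ccccc1)[C@H]1[C@H](C(=O)O[C@H](Cc2ccc(OCc3ccccc3)c(OCc3ccccc3)c2)C(=O)OCc2ccccc2)[C@H](C(=O)O)[C@H]1C(=O)O
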